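The dihydrofuran ring is cut at C2–C3. C3, a diarylmethine, is traced back to a rhodium-bound diaryl carbene. C2, an oxygen-bearing benzylic CH, is traced back to the OCH2 group of an aryl benzyl ether. Until O1 is tied to C2, the benzo ring is symmetric about the C3a–C6 line. Both oxygens ortho to C3a can therefore carry the same 4-(benzyloxy)benzyl group, and either one gives the same product. One enantioselective 1,5-C–H insertion forms C2–C3, closes the ring and sets both stereocentres. The precursor is a diaryldiazomethane whose five phenol oxygens all bear that group. Hydrogenolysis and acid equilibration of C2 then finish.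

Key step: step 7

**Abbreviations and remarks**

- BOB = 4-(benzyloxy)benzyl, CH2–C6H4–OCH2Ph.
- Rh2(PTAD)4 = dirhodium tetrakis[N-phthaloyl-(1-adamantyl)glycinate].
- Atom numbers are those of 2,3-dihydrobenzofuran.

Protecting-group logic:
- The methyl ethers serve only for the directed lithiation. BBr3 removes all of them at the stage of the achiral, robust benzophenone, where no choice between ethers is needed.
- One alkylating agent then covers all five phenols. Two copies act as insertion partners and three as spectators.
- The target holds no alkene, so every BOB and benzyl group can leave by neutral hydrogenolysis. The acid-labile dihydrobenzofuran never meets a strong Lewis acid, and no free benzylic cations are released beside unprotected resorcinol rings.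

The enantiomer of the catalyst in step 7 is chosen to give the (3S) series. The sense is to be verified on the first run. Both enantiomers of Rh2(PTAD)4 are equally available.

**Step 1**
Reactants: 1 (E)-3,4',5-trimethoxystilbene
Product: 2 1,3-dimethoxy-5-[2-(4-methoxyphenyl)ethyl]benzene (3,4',5-trimethoxybibenzyl)
Conditions: H2 (1 atm), 10% Pd/C, EtOAc, rt
Reagents that add atoms: none
Why: Catalytic hydrogenation saturates the only alkene while the aryl methyl ethers stay inert, and it removes a group that would otherwise undergo carbolithiation in the next step.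

**Step 2**
Reactants: 2 3,4',5-trimethoxybibenzyl; 3 3,5-dimethoxybenzoyl chloride
Product: 5 {2,6-dimethoxy-4-[2-(4-methoxyphenyl)ethyl]phenyl}(3,5-dimethoxyphenyl)methanone, via aryllithium 4 (not isolated)
Conditions: n-BuLi, THF, 0 °C to rt; then cannulated into 3 (1.3 equiv), THF, −78 °C to 0 °C
Reagents that add atoms: 3,5-dimethoxybenzoyl chloride 3, COc1cc(cc(OC)c1)C(Cl)=O; n-butyllithium, [Li]CCCC (lithium of 4 only)
Why: In this directed ortho-metalation the two methoxy groups jointly steer n-BuLi to the carbon between them (para to the side chain), and acylation by inverse addition stops at the ketone because its carbonyl is shielded by two ortho methoxy groups against a second, equally hindered aryllithium.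

**Step 3**
Reactants: 5 pentamethoxy ketone
Product: 6 {2,6-dihydroxy-4-[2-(4-hydroxyphenyl)ethyl]phenyl}(3,5-dihydroxyphenyl)methanone
Conditions: BBr3 (10 equiv), CH2Cl2, −78 °C to rt; then H2O
Reagents that add atoms: none
Why: Exhaustive Lewis-acid cleavage of aryl methyl ethers (BBr3 demethylation) needs no selectivity here and acts on an achiral benzophenone that has no acid-labile bond and no ortho leaving group for xanthone formation.

**Step 4**
Reactants: 6 pentahydroxy ketone; 7 4-(benzyloxy)benzyl chloride
Product: 8 {2,6-bis(BOB-oxy)-4-[2-(4-BOB-oxyphenyl)ethyl]phenyl}[3,5-bis(BOB-oxy)phenyl]methanone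
Conditions: 7 (5.5 equiv), K2CO3, DMF, 70 °C
Reagents that add atoms: 4-(benzyloxy)benzyl chloride 7, ClCc1ccc(OCc2ccccc2)cc1
Why: This exhaustive Williamson ether synthesis uses a reactive 4-alkoxybenzyl chloride, with warming in a dipolar aprotic solvent to drive the two chelated, hindered ortho phenols to completion after the three free ones.

**Step 5**
Reactants: 8 penta-BOB ketone
Product: 9 hydrazone of 8 (C=N geometry of no consequence)
Conditions: N2H4·H2O (excess), AcOH (cat.), n-BuOH–1,4-dioxane, 110 °C, sealed tube, Ar
Reagents that add atoms: hydrazine monohydrate, NN.O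
Why: Acid-catalysed hydrazone condensation of a diaryl ketone is pushed by a large excess of the small nucleophile and by heat to overcome the two ortho ethers, and benzylic aryl ethers tolerate hot hydrazine.

**Step 6**
Reactants: 9 hydrazone
Product: 10 {2,6-bis(BOB-oxy)-4-[2-(4-BOB-oxyphenyl)ethyl]phenyl}[3,5-bis(BOB-oxy)phenyl]diazomethane
Conditions: activated MnO2 (8 equiv), CH2Cl2, 0 °C to rt, dark; filtered through Celite, concentrated cold, used without purification
Reagents that add atoms: none
Why: Dehydrogenation of a diaryl ketone hydrazone with MnO2 is the standard entry to diaryldiazomethanes, the ethers are not touched at this temperature, and the two ortho substituents slow azine formation.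

**Step 7**
Reactants: 10 diaryldiazomethane
Product: 11 cis-(2R,3S)-2-[4-(benzyloxy)phenyl]-3-[3,5-bis(BOB-oxy)phenyl]-4-(BOB-oxy)-6-{2-[4-(BOB-oxy)phenyl]ethyl}-2,3-dihydrobenzofuran
Conditions: Rh2(PTAD)4 (1 mol %) of the handedness that delivers (2R,3S)-11, 4 Å MS, CH2Cl2, 0 °C, slow addition of 10
Reagents that add atoms: none
Why: The dirhodium complex is attacked by the diazo carbon, nitrogen departs, and the rhodium carbene, moderated by two electron-rich aryl groups, takes up a C–H bond of a neighbouring OCH2Ar group through a concerted but asynchronous, hydride-shift-like transition state whose developing positive charge at C2 is carried by the ether oxygen and the 4-alkoxyphenyl ring. The closest known reaction type is the enantioselective intramolecular C–H insertion of diaryl dirhodium carbenes generated from 2-benzyloxybenzophenone hydrazones, which gives cis-2,3-diaryl-2,3-dihydrobenzofurans, and 10 differs from those substrates only in a second ortho ether and larger remote groups. The one new ring (O1–C2–C3–C3a–C7a) closes by 1,5-insertion, with C2–C3 forming through a five-membered cyclic transition state, and no other ring size is within reach because all remaining benzylic OCH2 groups sit meta or para and point away from the carbene. C3 is set by the carbene face left open by the bowl of phthalimido and adamantyl groups, and C2 by which enantiotopic hydrogen of the OCH2 group can be presented to that face, the compact arrangement with both aryl groups on one side of the forming ring giving the cis (2R,3S) isomer. The step needs chemoselectivity over azine formation and carbene dimerisation, which the ortho substituents, the slow addition and the low electrophilicity of the carbene secure. It needs no choice between the two ortho ethers, because rotation about the C3–C3a bond interchanges them and both lead to 11, the unused one becoming the C4 oxygen substituent.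

**Step 8**
Reactants: 11 protected cis-dihydrobenzofuran
Product: 12 cis-(2R,3S)-3-(3,5-dihydroxyphenyl)-2-(4-hydroxyphenyl)-6-[2-(4-hydroxyphenyl)ethyl]-2,3-dihydrobenzofuran-4-ol
Conditions: H2 (1 atm), 10% Pd/C, THF–MeOH, rt, stopped at full debenzylation
Reagents that add atoms: none
Why: Catalytic hydrogenolysis cleaves the nine primary benzylic C–O bonds, which reach the palladium surface far more easily than the secondary C2–O1 bond flanked by the C3 aryl group, and the neutral medium leaves both stereocentres untouched.

**Step 9**
Reactants: 12 cis-pentaphenol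
Product: 13 trans-(2S,3S)-3-(3,5-dihydroxyphenyl)-2-(4-hydroxyphenyl)-6-[2-(4-hydroxyphenyl)ethyl]-2,3-dihydrobenzofuran-4-ol (target)
Conditions: TFA, CH2Cl2–HFIP, 0 °C to rt, high dilution
Reagents that add atoms: none
Why: In this acid-catalysed epimerisation by reversible SN1-type ring opening, protonated O1 leaves C2 as a 4-hydroxybenzyl cation, either of the two equivalent ortho phenols recloses the ring to the same constitution, and the equilibrium settles on the less crowded trans isomer with C2 now (S), while C3 never ionises and keeps the (S) configuration set in step 7.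

**Compound list**

1 | (E)-3,4',5-trimethoxystilbene | COc1ccc(/C=C/c2cc(OC)cc(OC)c2)cc1 | starting material
2 | 1,3-dimethoxy-5-[2-(4-methoxyphenyl)ethyl]benzene | COc1ccc(CCc2cc(OC)cc(OC)c2)cc1 | intermediate
3 | 3,5-dimethoxybenzoyl chloride | COc1cc(cc(OC)c1)C(Cl)=O | starting material
4 | 2,6-dimethoxy-4-[2-(4-methoxyphenyl)ethyl]phenyllithium | [Li]c1c(OC)cc(CCc2ccc(OC)cc2)cc1OC | intermediate
5 | {2,6-dimethoxy-4-[2-(4-methoxyphenyl)ethyl]phenyl}(3,5-dimethoxyphenyl)methanone | COc1ccc(CCc2cc(OC)c(C(=O)c3cc(OC)cc(OC)c3)c(OC)c2)cc1 | intermediate
6 | {2,6-dihydroxy-4-[2-(4-hydroxyphenyl)ethyl]phenyl}(3,5-dihydroxyphenyl)methanone | Oc1ccc(CCc2cc(O)c(C(=O)c3cc(O)cc(O)c3)c(O)c2)cc1 | intermediate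
7 | 4-(benzyloxy)benzyl chloride | ClCc1ccc(OCc2ccccc2)cc1 | starting material
8 | penta-BOB ether of ketone 6 | O=C(c1cc(OCc2ccc(OCc3ccccc3)cc2)cc(OCc2ccc(OCc3ccccc3)cc2)c1)c1c(OCc2ccc(OCc3ccccc3)cc2)cc(CCc2ccc(OCc3ccc(OCc4ccccc4)cc3)cc2)cc1OCc1ccc(OCc2ccccc2)cc1 | intermediate
9 | hydrazone of 8 | NN=C(c1cc(OCc2ccc(OCc3ccccc3)cc2)cc(OCc2ccc(OCc3ccccc3)cc2)c1)c1c(OCc2ccc(OCc3ccccc3)cc2)cc(CCc2ccc(OCc3ccc(OCc4ccccc4)cc3)cc2)cc1OCc1ccc(OCc2ccccc2)cc1 | intermediate
10 | penta-BOB diaryldiazomethane | [N-]=[N+]=C(c1cc(OCc2ccc(OCc3ccccc3)cc2)cc(OCc2ccc(OCc3ccccc3)cc2)c1)c1c(OCc2ccc(OCc3ccccc3)cc2)cc(CCc2ccc(OCc3ccc(OCc4ccccc4)cc3)cc2)cc1OCc1ccc(OCc2ccccc2)cc1 | intermediate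
11 | protected cis-(2R,3S)-2,3-diaryl-2,3-dihydrobenzofuran | c1ccccc1COc1ccc(COc2ccc(CCc3cc(OCc5ccc(OCc6ccccc6)cc5)c4c(c3)O[C@@H](c3ccc(OCc5ccccc5)cc3)[C@H]4c3cc(OCc5ccc(OCc6ccccc6)cc5)cc(OCc5ccc(OCc6ccccc6)cc5)c3)cc2)cc1 | intermediate
12 | cis-(2R,3S)-pentaphenol | Oc1ccc(CCc2cc(O)c3c(c2)O[C@@H](c2ccc(O)cc2)[C@H]3c2cc(O)cc(O)c2)cc1 | intermediate
13 | trans-(2S,3S)-pentaphenol, CNP0315602.1 | Oc1ccc(CCc2cc(O)c3c(c2)O[C@H](c2ccc(O)cc2)[C@H]3c2cc(O)cc(O)c2)cc1 | target

Total step count: 9. Longest linear sequence: 9 steps, from 1 to 13; 3 and 7 are purchased reagents.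

**Steps most likely to fail**

Step 7. The crowded diazo carbon may reach the rhodium centre inside the bowl of bulky chiral ligands only slowly. Uncatalysed nitrogen loss and azine formation could then take over, or the two carbene faces could be poorly differentiated. The fallback gives up catalyst control and resolves instead. Setting out from 10, the sterically open achiral Rh2(OAc)4 in CH2Cl2 should perform the same 1,5-insertion. It should give 11 as a racemate with its mirror image, the (2S,3R)-cis-dihydrobenzofuran F1. Preparative chromatography on a polysaccharide-based chiral stationary phase separates the two, and the route is rejoined at 11.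

Step 5. Addition of hydrazine to a carbonyl screened on both faces by ortho ethers may be too slow. Prolonged heating also invites displacement of an ortho ether by the hydrazone nitrogen, with ring closure to an indazole. The fallback raises the electrophilicity of the carbon instead of forcing the condensation. Setting out from 8, thionation with Lawesson's reagent in toluene at 90 °C gives the diaryl thioketone F2. Its C=S bond exchanges with N2H4·H2O in THF–EtOH at rt, with loss of hydrogen sulfide. The route is rejoined at 9.

Step 8. Over-reduction may occur once the primary ethers are gone, with the palladium surface also cleaving the secondary benzylic C2–O1 bond of the strained cis ring. The fallback replaces reduction by Lewis-acid dealkylation. Setting out from 11, BCl3 with pentamethylbenzene as a non-basic cation trap in CH2Cl2 at −78 °C strips all benzyl and BOB ethers. Any reversible ionisation of C2–O1 under these conditions only anticipates the equilibration. The crude pentaphenol rejoins the route at 12 and is carried through step 9.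

**Further compounds**

F1 | step 7 | (2S,3R)-cis enantiomer of 11 | c1ccccc1COc1ccc(COc2ccc(CCc3cc(OCc5ccc(OCc6ccccc6)cc5)c4c(c3)O[C@H](c3ccc(OCc5ccccc5)cc3)[C@@H]4c3cc(OCc5ccc(OCc6ccccc6)cc5)cc(OCc5ccc(OCc6ccccc6)cc5)c3)cc2)cc1
F2 | step 5 | penta-BOB diaryl thioketone | S=C(c1cc(OCc2ccc(OCc3ccccc3)cc2)cc(OCc2ccc(OCc3ccccc3)cc2)c1)c1c(OCc2ccc(OCc3ccccc3)cc2)cc(CCc2ccc(OCc3ccc(OCc4ccccc4)cc3)cc2)cc1OCc1ccc(OCc2ccccc2)cc1
F0 | step 8 | none | none
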